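**Retrosynthetic overview**
- Daphnodorin D2 comes from its hexa-O-benzyl ether by one global hydrogenolysis.
- The flavone C3–flavan C8 bond comes from a Negishi coupling of C3-zincated tri-O-benzylapigenin (flavone rings A, C and B bought in as apigenin) with a (2S)-8-bromo-tri-O-benzylflavan.
- The bromoflavan comes from (2S)-4'-benzyloxy-5,7-dihydroxyflavan by O-benzylation and C8-selective bromination.
- Key step: the flavan O1–C2 bond, the pyran ring and the only stereocentre come from a catalytic enantioselective 6-endo hydroalkoxylation of a 2-cinnamylphloroglucinol, whose two ortho hydroxyls are equivalent.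
- The cinnamylphloroglucinol comes from phloroglucinol and a 1-arylallyl alcohol (Friedel–Crafts), itself from 4-benzyloxybenzaldehyde and vinyl Grignard; the flavan pyran ring is the only ring built (step 3).

Assumption: the SMILES gives no axial descriptor, so the C3–C8 axis is treated as not configurationally fixed and only flavan C2 (S) is controlled; the antipode of the step 3 catalyst that gives 2S is fixed in a first screen.

**Step 1**
Reactants: 1 4-(benzyloxy)benzaldehyde; 2 vinylmagnesium bromide
Product: 3 rac-1-[4-(benzyloxy)phenyl]prop-2-en-1-ol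
Conditions: CH2=CHMgBr (1.2 equiv), THF, 0 °C; sat. aq NH4Cl
Reagents that add atoms: none
Why: Grignard 1,2-addition of a vinyl nucleophile to an aromatic aldehyde; the carbinol centre is racemic and is erased in step 2.

**Step 2**
Reactants: 3 rac-1-[4-(benzyloxy)phenyl]prop-2-en-1-ol; 4 phloroglucinol
Product: 5 2-[(2E)-3-[4-(benzyloxy)phenyl]prop-2-en-1-yl]benzene-1,3,5-triol
Conditions: 4 (4 equiv), (PhO)2P(O)OH (5 mol%), MeCN, 0 → 25 °C
Reagents that add atoms: none
Why: Friedel–Crafts allylation in which the weak acid ionises the doubly activated allylic alcohol to a 1-arylallyl cation that the phloroglucinol ring attacks at the unsubstituted terminus to give the conjugated E-cinnamyl product, with excess 4 suppressing double alkylation and the acid too weak to protonate the product styrene.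

**Step 3**
Reactants: 5 2-[(2E)-3-[4-(benzyloxy)phenyl]prop-2-en-1-yl]benzene-1,3,5-triol
Product: 6 (2S)-2-[4-(benzyloxy)phenyl]-3,4-dihydro-2H-chromene-5,7-diol
Conditions: chiral imidodiphosphorimidate Brønsted acid (IDPi built from two 3,3'-bis[3,5-bis(trifluoromethyl)phenyl]-BINOL units with N-SO2CF3 groups, one antipode, 5 mol%), CHCl3 (0.02 M), −20 → 0 °C
Reagents that add atoms: none
Why: Proposed new method: catalytic enantioselective 6-endo hydroalkoxylation of a 2-cinnamylphenol, in which the confined chiral acid protonates the styrenyl double bond at C3 (Markovnikov) to give the 4-benzyloxybenzylic cation as a contact ion pair inside the chiral anion pocket, and one of the two equivalent ortho hydroxyls, hydrogen-bonded to the counter-anion, closes the pyran ring on one face of the cation so that C2 is set as S by the chosen catalyst antipode (low temperature and high dilution keep ring closure kinetic and suppress re-ionisation and intermolecular arylation); the closest known reactions are the racemic acid-catalysed cyclisation of 2-cinnamylphenols to flavans and the asymmetric intramolecular hydroalkoxylation of unactivated alkenes to tetrahydrofurans with the same acid class.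

**Step 4**
Reactants: 6 (2S)-2-[4-(benzyloxy)phenyl]-3,4-dihydro-2H-chromene-5,7-diol
Product: 7 (2S)-5,7-bis(benzyloxy)-2-[4-(benzyloxy)phenyl]-3,4-dihydro-2H-chromene
Conditions: BnBr (2.3 equiv), K2CO3, DMF, 25 °C
Reagents that add atoms: benzyl bromide, BrCc1ccccc1
Why: Williamson ether synthesis on the two phenols under mild base, as in the O-benzylation of flavan-3-ols, which does not touch the C2 stereocentre.

**Step 5**
Reactants: 7 (2S)-5,7-bis(benzyloxy)-2-[4-(benzyloxy)phenyl]-3,4-dihydro-2H-chromene
Product: 8 (2S)-5,7-bis(benzyloxy)-2-[4-(benzyloxy)phenyl]-8-bromo-3,4-dihydro-2H-chromene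
Conditions: NBS (1.0 equiv), CH2Cl2, −78 → 0 °C
Reagents that add atoms: N-bromosuccinimide, O=C1CCC(=O)N1Br
Why: Electrophilic aromatic bromination of the triply oxygen-activated ring A, which goes to C8 (flanked by the ring oxygen, less hindered than C6 between two benzyloxy groups) as with 5,7-di-O-benzyl flavan-3-ols, while ring B is far less activated.

**Step 6**
Reactants: 9 apigenin
Product: 10 5,7-bis(benzyloxy)-2-[4-(benzyloxy)phenyl]-4H-chromen-4-one
Conditions: BnBr (3.6 equiv), K2CO3, DMF, 80 °C
Reagents that add atoms: benzyl bromide, BrCc1ccccc1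
Why: Williamson ether synthesis, with heating needed to alkylate the chelated 5-hydroxyl after the 7- and 4'-hydroxyls.

**Step 7**
Reactants: 10 5,7-bis(benzyloxy)-2-[4-(benzyloxy)phenyl]-4H-chromen-4-one; 8 (2S)-5,7-bis(benzyloxy)-2-[4-(benzyloxy)phenyl]-8-bromo-3,4-dihydro-2H-chromene
Product: 12 hexa-O-benzyl daphnodorin D2, via C3-zincated tri-O-benzylapigenin 11 (not isolated)
Conditions: 10 (1.2 equiv), TMPZnCl·LiCl (1.3 equiv; TMP = 2,2,6,6-tetramethylpiperidide), THF, 25 °C; then 8 (1.0 equiv), Pd(OAc)2 (4 mol%), SPhos (8 mol%), THF, 60 °C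
Reagents that add atoms: none
Why: Carbonyl-assisted C3 zincation of the flavone by the hindered zinc amide followed by Negishi cross-coupling, in which the bulky electron-rich biarylphosphine lets zerovalent palladium insert into the hindered electron-rich aryl bromide and couple the two doubly ortho-substituted carbons without touching the C2 stereocentre.

**Step 8**
Reactants: 12 hexa-O-benzyl daphnodorin D2
Product: 13 daphnodorin D2
Conditions: H2 (1 atm), Pd(OH)2/C, THF/MeOH, 25 °C
Reagents that add atoms: none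
Why: Heterogeneous hydrogenolysis of the six benzyl aryl ethers under neutral conditions, which at 1 atm leaves the tetrasubstituted chromone double bond and the cyclic C2–O1 benzylic ether intact (as in debenzylation of protected flavan-3-ols), so the 2S centre is preserved.

**Compound list**
1 | 4-(benzyloxy)benzaldehyde | O=Cc1ccc(OCc2ccccc2)cc1 | starting material
2 | vinylmagnesium bromide | C=C[Mg]Br | starting material
3 | rac-1-[4-(benzyloxy)phenyl]prop-2-en-1-ol | C=CC(O)c1ccc(OCc2ccccc2)cc1 | intermediate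
4 | phloroglucinol (benzene-1,3,5-triol) | Oc1cc(O)cc(O)c1 | starting material
5 | 2-[(2E)-3-[4-(benzyloxy)phenyl]prop-2-en-1-yl]benzene-1,3,5-triol | Oc1cc(O)c(C/C=C/c2ccc(OCc3ccccc3)cc2)c(O)c1 | intermediate
6 | (2S)-2-[4-(benzyloxy)phenyl]-3,4-dihydro-2H-chromene-5,7-diol | Oc1cc(O)c2c(c1)O[C@H](c1ccc(OCc3ccccc3)cc1)CC2 | intermediate
7 | (2S)-5,7-bis(benzyloxy)-2-[4-(benzyloxy)phenyl]-3,4-dihydro-2H-chromene | C(c1ccccc1)Oc1cc(OCc2ccccc2)c2c(c1)O[C@H](c1ccc(OCc3ccccc3)cc1)CC2 | intermediate
8 | (2S)-5,7-bis(benzyloxy)-2-[4-(benzyloxy)phenyl]-8-bromo-3,4-dihydro-2H-chromene | C(c1ccccc1)Oc1cc(OCc2ccccc2)c2c(c1Br)O[C@H](c1ccc(OCc3ccccc3)cc1)CC2 | intermediate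
9 | apigenin (5,7-dihydroxy-2-(4-hydroxyphenyl)-4H-chromen-4-one) | O=c1cc(-c2ccc(O)cc2)oc2cc(O)cc(O)c12 | starting material
10 | 5,7-bis(benzyloxy)-2-[4-(benzyloxy)phenyl]-4H-chromen-4-one (tri-O-benzylapigenin) | O=c1cc(-c2ccc(OCc3ccccc3)cc2)oc2cc(OCc3ccccc3)cc(OCc3ccccc3)c12 | intermediate
11 | chloro{5,7-bis(benzyloxy)-2-[4-(benzyloxy)phenyl]-4-oxo-4H-chromen-3-yl}zinc (as its LiCl complex, not isolated) | O=c1c([Zn]Cl)c(-c2ccc(OCc3ccccc3)cc2)oc2cc(OCc3ccccc3)cc(OCc3ccccc3)c12 | intermediate
12 | 5,7-bis(benzyloxy)-3-{(2S)-5,7-bis(benzyloxy)-2-[4-(benzyloxy)phenyl]-3,4-dihydro-2H-chromen-8-yl}-2-[4-(benzyloxy)phenyl]-4H-chromen-4-one (hexa-O-benzyl daphnodorin D2) | O=c1c(-c2c(OCc3ccccc3)cc(OCc3ccccc3)c3c2O[C@H](c2ccc(OCc4ccccc4)cc2)CC3)c(-c2ccc(OCc3ccccc3)cc2)oc2cc(OCc3ccccc3)cc(OCc3ccccc3)c12 | intermediate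
13 | daphnodorin D2, 3-[(2S)-5,7-dihydroxy-2-(4-hydroxyphenyl)-3,4-dihydro-2H-chromen-8-yl]-5,7-dihydroxy-2-(4-hydroxyphenyl)-4H-chromen-4-one | O=c1c(-c2c(O)cc(O)c3c2O[C@H](c2ccc(O)cc2)CC3)c(-c2ccc(O)cc2)oc2cc(O)cc(O)c12 | target

**Step count and risks**
Total steps: 8. Longest linear sequence: 7 (steps 1, 2, 3, 4, 5, 7, 8); step 6 is the one-step side branch.

Risk 1, step 3 (the proposed new hydroalkoxylation). The enantioselectivity may be low, or the 4'-alkoxy-stabilised benzylic C2–O1 bond may re-ionise under the strong acid and erode the ee. The fallback uses known chemistry and sets out from 5. Heating 5 with p-TsOH·H2O (10 mol%) in MeCN at 60 °C gives, by the established acid-catalysed cyclisation of cinnamylphenols, racemic 2-[4-(benzyloxy)phenyl]-3,4-dihydro-2H-chromene-5,7-diol F2. Preparative chiral-phase supercritical-fluid chromatography then separates the 2S enantiomer from (2R)-2-[4-(benzyloxy)phenyl]-3,4-dihydro-2H-chromene-5,7-diol F3, and the route is rejoined at 6.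

Risk 2, step 7 (Negishi coupling of two doubly ortho-substituted partners). Zincation at C3 may be incomplete, or the hindered, electron-rich bromide 8 may couple slowly. The fallback reverses the polarity and sets out from 10 and 8. Compound 10 is lithiated at C3 with LiN(iPr)2 in THF at −78 °C and quenched with I2 to give 5,7-bis(benzyloxy)-2-[4-(benzyloxy)phenyl]-3-iodo-4H-chromen-4-one F4. Compound 8 undergoes bromine–lithium exchange (n-BuLi, THF, −78 °C), then B(OMe)3 and aqueous acid, to give [(2S)-5,7-bis(benzyloxy)-2-[4-(benzyloxy)phenyl]-3,4-dihydro-2H-chromen-8-yl]boronic acid F5. Suzuki–Miyaura coupling of F4 with F5 (Pd(OAc)2, SPhos, K3PO4, toluene/H2O, 90 °C) rejoins the route at 12.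

Risk 3, step 2 (Friedel–Crafts allylation). Over-alkylation of phloroglucinol or premature acid-mediated cyclisation to racemic flavan could occur. The fallback avoids acid and free cations and sets out from 3. Methyl chloroformate and pyridine in CH2Cl2 at 0 °C give methyl 1-[4-(benzyloxy)phenyl]prop-2-en-1-yl carbonate F1. With Pd(PPh3)4 (zerovalent palladium, 3 mol%) and 4 (3 equiv) in THF at 25 °C, F1 undergoes Tsuji–Trost allylation through the π-allyl complex at the unsubstituted terminus; any O-allyl ether re-ionises under the catalyst and funnels to the C-allyl product, rejoining the route at 5.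

**Further compounds**
F1 | step 2 | methyl 1-[4-(benzyloxy)phenyl]prop-2-en-1-yl carbonate (racemic) | C=CC(OC(=O)OC)c1ccc(OCc2ccccc2)cc1
F2 | step 3 | rac-2-[4-(benzyloxy)phenyl]-3,4-dihydro-2H-chromene-5,7-diol | Oc1cc(O)c2c(c1)OC(c1ccc(OCc3ccccc3)cc1)CC2
F3 | step 3 | (2R)-2-[4-(benzyloxy)phenyl]-3,4-dihydro-2H-chromene-5,7-diol | Oc1cc(O)c2c(c1)O[C@@H](c1ccc(OCc3ccccc3)cc1)CC2
F4 | step 7 | 5,7-bis(benzyloxy)-2-[4-(benzyloxy)phenyl]-3-iodo-4H-chromen-4-one | O=c1c(I)c(-c2ccc(OCc3ccccc3)cc2)oc2cc(OCc3ccccc3)cc(OCc3ccccc3)c12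
F5 | step 7 | [(2S)-5,7-bis(benzyloxy)-2-[4-(benzyloxy)phenyl]-3,4-dihydro-2H-chromen-8-yl]boronic acid | C(c1ccccc1)Oc1cc(OCc2ccccc2)c2c(c1B(O)O)O[C@H](c1ccc(OCc3ccccc3)cc1)CC2
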